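**Retrosynthetic overview**

1. Feature: the 3,7-dioxabicyclo[3.3.0]octane core (tetrahydrofuran rings C1–C2–O3–C4–C5 and C5–C6–O7–C8–C1) is a 2,3-dibenzylbutane-1,4-diol oxidised at its two benzylic carbons C2 and C6. Ring B (on C2) and ring A (on C6) each hold an oxygen para to that carbon, so as free phenols both ArCH2 groups can be raised to p-quinone methides, and only C1 and C5 must be in place beforehand.
2. Endgame: global desilylation, preceded by formation of the ring B–Cα bond of the keto arm. That bond comes from a stereoconvergent nickel Negishi coupling of the ring-B arylzinc (from the bromide) with a racemic α-bromoketone made from acetovanillone.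
3. Ring C (dihydrofuran): syn hydrogenation of a benzofuran, itself made by Larock heteroannulation of the ring-A iodophenol with a vanillin-derived arylpropargyl alcohol. Bromine and iodine keep rings B and A apart.
4. Core: C2–O3 and C6–O7 by twofold DDQ cycloetherification of the halogenated (2R,3R)-dibenzylbutanediol. The diol comes from Stobbe condensation, asymmetric hydrogenation (C1), lactonisation, trans enolate alkylation (C5), reduction and MOM removal.
5. Ring order: temporary butyrolactone, then both tetrahydrofuran rings in one operation, then furan ring C, which is saturated two steps later.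

Key step: step 11

Assumption: the SMILES is read literally, that is (1R,2S,5R,6S) exo,exo furofuran, a cis (2'S,3'S) dihydrobenzofuran and an (S) keto-arm centre; the hand to be used for each chiral ligand is the one expected to give the stated product, is to be confirmed on a model substrate, and the antipode of each ligand is equally available.

Labels: ring A = arene on C6 (later the benzo ring of the dihydrobenzofuran); ring B = arene on C2 (carries the keto arm); ring C = the (dihydro)furan ring with atoms O1', C2', C3'; ring D = guaiacyl group on C2'; ring E = guaiacyl group of the ketone.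

**Step 1**
Reactants: 1 5-bromovanillin
Product: 2 3-bromo-5-methoxy-4-(methoxymethoxy)benzaldehyde
Conditions: MOMCl, i-Pr2NEt, CH2Cl2, 0 °C → rt
Reagents that add atoms: chloromethyl methyl ether, COCCl
Why: Williamson-type O-alkylation of the phenol; the MOM acetal withstands the alkoxide, hydride and enolate steps ahead (an aryl silyl ether would not survive the Stobbe base) and can later be removed without hydrogenolysis, which the aryl halides forbid.

**Step 2**
Reactants: 2 3-bromo-5-methoxy-4-(methoxymethoxy)benzaldehyde; 3 dimethyl succinate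
Product: 4 (E)-4-[3-bromo-5-methoxy-4-(methoxymethoxy)phenyl]-3-(methoxycarbonyl)but-3-enoic acid
Conditions: NaOMe, MeOH, reflux; then dilute HCl, 0 °C
Reagents that add atoms: none
Why: Stobbe condensation, in which the succinate enolate adds to the aldehyde, the alkoxide closes to a paraconic ester and E1cB opening gives the half-ester, the E alkene (aryl trans to CO2Me) being favoured on steric grounds.

**Step 3**
Reactants: 4 (E)-half-ester
Product: 5 (3R)-4-[3-bromo-5-methoxy-4-(methoxymethoxy)phenyl]-3-(methoxycarbonyl)butanoic acid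
Conditions: [Rh(cod)Cl]2 (0.5 mol%), (S,S)-MOD-DIOP (1.1 mol%), Et3N (1 equiv), H2 (5 bar), MeOH, 30 °C; then dilute HCl
Reagents that add atoms: none
Why: carboxylate-directed rhodium-catalysed asymmetric hydrogenation of an arylidenesuccinic half-ester, a standard entry to (R)-benzylsuccinates, in which two-point binding of alkene and carboxylate to the chiral bisphosphine complex fixes the face and sets future C1 as R while the aryl bromide is inert to this homogeneous catalyst.

**Step 4**
Reactants: 5 (R)-half-ester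
Product: 7 (4R)-4-[3-bromo-5-methoxy-4-(methoxymethoxy)benzyl]dihydrofuran-2(3H)-one, via hydroxy acid 6 (not isolated)
Conditions: KOH (1 equiv), EtOH; CaCl2, NaBH4, EtOH, −10 °C → rt; then 1 M HCl to pH 3, 0 °C → rt
Reagents that add atoms: none
Why: chemoselective borohydride reduction, since the carboxylate salt is inert to Ca(BH4)2 while the methyl ester is reduced, and brief acidification lactonises the γ-hydroxy acid without touching the stereocentre or the MOM group.

**Step 5**
Reactants: 8 5-iodovanillin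
Product: 9 3-iodo-5-methoxy-4-(methoxymethoxy)benzaldehyde
Conditions: MOMCl, i-Pr2NEt, CH2Cl2, 0 °C → rt
Reagents that add atoms: chloromethyl methyl ether, COCCl
Why: the same Williamson-type phenol protection as in step 1, so that both phenols can be released together just before the key step.

**Step 6**
Reactants: 9 3-iodo-5-methoxy-4-(methoxymethoxy)benzaldehyde
Product: 10 [3-iodo-5-methoxy-4-(methoxymethoxy)phenyl]methanol
Conditions: NaBH4, MeOH, 0 °C; then H2O
Reagents that add atoms: none
Why: borohydride reduction of an aromatic aldehyde, which leaves the aryl iodide and the acetal untouched.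

**Step 7**
Reactants: 10 [3-iodo-5-methoxy-4-(methoxymethoxy)phenyl]methanol
Product: 11 5-(bromomethyl)-1-iodo-3-methoxy-2-(methoxymethoxy)benzene
Conditions: CBr4, PPh3, CH2Cl2, 0 °C
Reagents that add atoms: carbon tetrabromide, BrC(Br)(Br)Br
Why: Appel bromination, chosen because it is neutral and so spares the acid-labile MOM ether that PBr3 or HBr would endanger.

**Step 8**
Reactants: 7 (R)-lactone; 11 benzyl bromide
Product: 13 (3R,4R)-4-[3-bromo-5-methoxy-4-(methoxymethoxy)benzyl]-3-[3-iodo-5-methoxy-4-(methoxymethoxy)benzyl]dihydrofuran-2(3H)-one, via lithium enolate 12 (not isolated)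
Conditions: LiN(SiMe3)2 (1.05 equiv), THF, −78 °C; then 11, DMPU, −78 → −40 °C
Reagents that add atoms: none
Why: enolate alkylation of a β-substituted γ-butyrolactone, in which the bromide approaches anti to the C4 benzyl group and so gives the trans lactone and sets future C5, while the silylamide base causes neither halogen–metal exchange nor ring metalation.

**Step 9**
Reactants: 13 trans-lactone
Product: 14 (2R,3R)-2-[3-bromo-5-methoxy-4-(methoxymethoxy)benzyl]-3-[3-iodo-5-methoxy-4-(methoxymethoxy)benzyl]butane-1,4-diol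
Conditions: LiBH4, THF, 0 °C → rt; then H2O
Reagents that add atoms: none
Why: lactone reduction with LiBH4, preferred to LiAlH4 because it leaves aryl iodide and bromide intact, and no stereocentre is involved.

**Step 10**
Reactants: 14 bis-MOM diol
Product: 15 (2R,3R)-2-(3-bromo-4-hydroxy-5-methoxybenzyl)-3-(4-hydroxy-3-iodo-5-methoxybenzyl)butane-1,4-diol
Conditions: conc. HCl (cat.), MeOH, 40 °C
Reagents that add atoms: none
Why: acid-catalysed acetal exchange (MOM methanolysis) frees both phenols under conditions too mild for cyclodehydration of the 1,4-diol.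

**Step 11**
Reactants: 15 (2R,3R)-tetraol
Product: 19 (1R,2S,5R,6S)-2-(3-bromo-4-hydroxy-5-methoxyphenyl)-6-(4-hydroxy-3-iodo-5-methoxyphenyl)-3,7-dioxabicyclo[3.3.0]octane (5-bromo-5'-iodopinoresinol), via C2 quinone methide 16 (not isolated), via monocyclised tetrahydrofuran 17 (not isolated), via C6 quinone methide 18 (not isolated)
Conditions: DDQ (2.05 equiv, portionwise), 4 Å molecular sieves, CH2Cl2–1,4-dioxane, 0 °C, short contact; filtration, aq NaHCO3 wash
Reagents that add atoms: none
Why: DDQ removes a net hydride (electron, proton, electron by way of the phenol) from the 4-hydroxybenzyl CH2 at C2 to give quinone methide 16, the C4 hydroxyl adds to its exocyclic carbon and rearomatises ring B to 17, and a second equivalent repeats the sequence at C6 through 18 using the C8 hydroxyl, the order of the two oxidations being immaterial. The closest known reaction type is the DDQ-mediated benzylic oxidative cycloetherification of hydroxy-tethered 4-oxygenated alkylarenes to 2-aryl cyclic ethers, and the closures themselves are those of the biomimetic quinone methide route to furofurans. Both rings close 5-exo-trig (O3 onto C2, O7 onto C6), and the hydroxyl on the neighbouring carbon could only form an oxetane, so the connectivity is fixed. C2 is set by addition to the quinone methide conformer that holds the aryl group anti to the C1 hydroxymethyl group (allylic strain), and C6 by the closure that leaves ring A on the convex exo face of the cis-bicyclooctane, whose cis fusion is dictated by the preset C1 and C5. The step needs oxygen attack to outrun Friedel–Crafts attack by the other arene (aryltetralin), phenoxyl coupling and over-oxidation, which is helped because the halogens block C5 of each ring and deactivate the neighbouring ring carbon, no acid is added and DDQ is limited to two equivalents at low temperature. DDQH2 precipitates from the medium and the contact time is short, so the kinetic exo,exo product should escape acid-mediated epimerisation at C2 and C6.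

**Step 12**
Reactants: 20 vanillin
Product: 21 3-methoxy-4-(triisopropylsilyloxy)benzaldehyde
Conditions: TIPSCl, imidazole, DMF, rt
Reagents that add atoms: chlorotriisopropylsilane, CC(C)[Si](Cl)(C(C)C)C(C)C
Why: phenol silylation, TIPS being chosen over TBS so that the aryl silyl ether survives butyllithium and the carbonate/DMF medium of the annulation and leaves with fluoride at the end.

**Step 13**
Reactants: 21 3-methoxy-4-(triisopropylsilyloxy)benzaldehyde
Product: 22 [4-(2,2-dibromovinyl)-2-methoxyphenoxy]triisopropylsilane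
Conditions: CBr4, PPh3, CH2Cl2, 0 °C
Reagents that add atoms: carbon tetrabromide, BrC(Br)(Br)Br
Why: first stage of the Corey–Fuchs sequence, a Wittig-type dibromoolefination of the aldehyde under neutral conditions.

**Step 14**
Reactants: 22 dibromoolefin
Product: 24 3-[3-methoxy-4-(triisopropylsilyloxy)phenyl]prop-2-yn-1-ol, via lithium acetylide 23 (not isolated)
Conditions: n-BuLi (2.1 equiv), THF, −78 → 0 °C; then (CH2O)n, 0 °C → rt; then H2O
Reagents that add atoms: formaldehyde (as paraformaldehyde), C=O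
Why: second stage of the Corey–Fuchs sequence (bromine–lithium exchange, 1,2-shift, deprotonation) followed by hydroxymethylation of the acetylide with formaldehyde.

**Step 15**
Reactants: 19 5-bromo-5'-iodopinoresinol; 24 arylpropargyl alcohol
Product: 25 (1R,2S,5R,6S)-2-(3-bromo-4-hydroxy-5-methoxyphenyl)-6-{3-(hydroxymethyl)-7-methoxy-2-[3-methoxy-4-(triisopropylsilyloxy)phenyl]benzofuran-5-yl}-3,7-dioxabicyclo[3.3.0]octane
Conditions: Pd(OAc)2 (5 mol%), LiCl (1 equiv), Na2CO3 (4 equiv), 24 (2 equiv), DMF, 90–100 °C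
Reagents that add atoms: none
Why: Larock heteroannulation, in which ligand-free zerovalent palladium inserts into the aryl iodide far faster than into the electron-rich aryl bromide, syn carbopalladation puts the ring-A carbon on the alkyne carbon bearing the small CH2OH and palladium on the aryl-bearing carbon, and C–O reductive elimination from the phenoxide closes furan ring C; any TIPS lost from ring D here is restored in step 16.

**Step 16**
Reactants: 25 benzofuran diol
Product: 26 tris-TIPS ether: (1R,2S,5R,6S)-2-[3-bromo-5-methoxy-4-(triisopropylsilyloxy)phenyl]-6-{7-methoxy-2-[3-methoxy-4-(triisopropylsilyloxy)phenyl]-3-[(triisopropylsilyloxy)methyl]benzofuran-5-yl}-3,7-dioxabicyclo[3.3.0]octane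
Conditions: TIPSOTf (2.4 equiv), 2,6-lutidine, CH2Cl2, −20 → 0 °C
Reagents that add atoms: triisopropylsilyl triflate, CC(C)[Si](OS(=O)(=O)C(F)(F)F)(C(C)C)C(C)C
Why: silyl triflate silylation caps the hindered ring-B phenol and the primary alcohol in one operation, TIPS being chosen on ring B because its oxygen-to-carbon (retro-Brook) migration in the later ortho-lithiated species is the slowest among common silyl groups.

**Step 17**
Reactants: 26 tris-TIPS benzofuran
Product: 27 (2'S,3'S)-cis-2',3'-dihydrobenzofuran: (1R,2S,5R,6S)-2-[3-bromo-5-methoxy-4-(triisopropylsilyloxy)phenyl]-6-{(2S,3S)-7-methoxy-2-[3-methoxy-4-(triisopropylsilyloxy)phenyl]-3-[(triisopropylsilyloxy)methyl]-2,3-dihydrobenzofuran-5-yl}-3,7-dioxabicyclo[3.3.0]octane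
Conditions: [Ru(cod)(2-methylallyl)2] (10 mol%), (R,R)-SINpEt·HBF4 {1,3-bis[(R)-1-(1-naphthyl)ethyl]imidazolinium tetrafluoroborate, 20 mol%}, KOt-Bu (30 mol%), toluene, 70 °C (preformation); then 26, H2 (80–100 bar), toluene, 25–40 °C
Reagents that add atoms: none
Why: Proposed new method: the ruthenium–NHC hydride formed from these components is known to saturate only the furan C2=C3 bond of 2-aryl- and 2-alkylbenzofurans with high enantioselectivity (closest known reaction type: asymmetric hydrogenation of 2-substituted benzofurans), because that bond is an enol ether with little aromatic stabilisation; here the same inner-sphere syn delivery of both hydrogens to one face is asked of a 2-aryl-3-(silyloxymethyl) and hence tetrasubstituted case, so that C2' and C3' are set together, cis by the syn addition and 2'S,3'S by the chiral pocket reading the 2-aryl group (the remote furofuran centres having no influence), while the aprotic non-acidic medium spares the benzylic ethers and the capped OH groups cannot quench the basic catalyst.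

**Step 18**
Reactants: 28 acetovanillone
Product: 29 1-[3-methoxy-4-(triisopropylsilyloxy)phenyl]ethanone
Conditions: TIPSCl, imidazole, DMF, rt
Reagents that add atoms: chlorotriisopropylsilane, CC(C)[Si](Cl)(C(C)C)C(C)C
Why: phenol silylation, the bulky TIPS group compensating for the higher lability of a silyl ether para to a ketone.

**Step 19**
Reactants: 29 1-[3-methoxy-4-(triisopropylsilyloxy)phenyl]ethanone
Product: 30 triisopropyl{2-methoxy-4-[1-(trimethylsilyloxy)vinyl]phenoxy}silane
Conditions: TMSOTf, Et3N, CH2Cl2, 0 °C; pentane extraction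
Reagents that add atoms: trimethylsilyl triflate, C[Si](C)(C)OS(=O)(=O)C(F)(F)F
Why: soft enolisation of an aryl methyl ketone to its silyl enol ether, which limits the next step to a single hydroxymethylation.

**Step 20**
Reactants: 30 silyl enol ether
Product: 31 3-hydroxy-1-[3-methoxy-4-(triisopropylsilyloxy)phenyl]propan-1-one
Conditions: 37% aq HCHO, Yb(OTf)3 (10 mol%), THF, rt
Reagents that add atoms: formaldehyde, C=O
Why: aqueous Mukaiyama aldol (hydroxymethylation) with a water-tolerant lanthanide triflate, which adds one formaldehyde unit only and is mild enough to avoid dehydration to the vinyl ketone.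

**Step 21**
Reactants: 31 β-hydroxy ketone
Product: 32 3-(tert-butyldimethylsilyloxy)-1-[3-methoxy-4-(triisopropylsilyloxy)phenyl]propan-1-one
Conditions: TBSCl, imidazole, DMF, 0 °C → rt
Reagents that add atoms: tert-butyldimethylsilyl chloride, CC(C)(C)[Si](C)(C)Cl
Why: standard silylation of a primary alcohol, giving a fluoride-labile group that is removed easily next to the sensitive arm centre at the end.

**Step 22**
Reactants: 32 β-silyloxy ketone
Product: 33 (Z)-trimethylsilyl enol ether of 32 (geometry without consequence)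
Conditions: TMSOTf, Et3N, CH2Cl2, 0 °C; pentane extraction
Reagents that add atoms: trimethylsilyl triflate, C[Si](C)(C)OS(=O)(=O)C(F)(F)F
Why: soft enolisation avoids a free metal enolate and hence E1cB loss of the β-silyloxy group.

**Step 23**
Reactants: 33 silyl enol ether
Product: 34 rac-2-bromo-3-(tert-butyldimethylsilyloxy)-1-[3-methoxy-4-(triisopropylsilyloxy)phenyl]propan-1-one
Conditions: NBS, THF, −78 → 0 °C
Reagents that add atoms: N-bromosuccinimide, O=C1CCC(=O)N1Br
Why: electrophilic α-bromination of a silyl enol ether in the absence of acid or amine, so that neither silyl ether cleavage nor elimination intervenes; the racemate is what the next step requires.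

**Step 24**
Reactants: 27 aryl bromide; 34 racemic α-bromoketone
Product: 37 pentasilylated target with (S) arm centre, via aryllithium 35 (not isolated), via arylzinc iodide 36 (not isolated)
Conditions: 27, t-BuLi (2.0 equiv), THF, −78 °C, 5 min; ZnI2 (1.1 equiv), −78 → 0 °C; then NiCl2·glyme (10 mol%), chiral pybox ligand [2,6-bis(4,5-disubstituted oxazolin-2-yl)pyridine, 13 mol%], rac-34 (1.6 equiv), glyme/THF, −30 °C
Reagents that add atoms: none
Why: stereoconvergent nickel/pybox Negishi arylation of a racemic α-bromoketone, in which both bromide enantiomers pass through the same α-keto radical and the chiral nickel–aryl complex decides the configuration (S, catalyst control, the other centres being remote), while the weakly basic arylzinc at −30 °C leaves the new enolisable tertiary centre intact and immediate zinc trapping at −78 °C forestalls silyl migration.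

**Step 25**
Reactants: 37 pentasilyl ether
Product: 38 target CNP0174045.1: (2S)-3-hydroxy-1-(4-hydroxy-3-methoxyphenyl)-2-{2-hydroxy-3-methoxy-5-[(1R,2S,5R,6S)-6-[(2S,3S)-2-(4-hydroxy-3-methoxyphenyl)-3-(hydroxymethyl)-7-methoxy-2,3-dihydrobenzofuran-5-yl]-3,7-dioxabicyclo[3.3.0]octan-2-yl]phenyl}propan-1-one
Conditions: HF·pyridine, excess pyridine, THF, 0 °C → rt (plastic vessel); pH 7 phosphate buffer
Reagents that add atoms: none
Why: fluoride-mediated global desilylation in a buffered, weakly acidic medium, chosen because basic fluoride would enolise or retro-aldolise the α-aryl-β-hydroxy ketone and would open the p-hydroxybenzyl ethers at C2, C6 and C2' through phenoxide-derived quinone methides, with loss of the cis ring C and exo,exo core configurations.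

**Compound list**

1 | 5-bromovanillin | COc1cc(C=O)cc(Br)c1O | starting material
2 | 3-bromo-5-methoxy-4-(methoxymethoxy)benzaldehyde | COCOc1c(Br)cc(C=O)cc1OC | intermediate
3 | dimethyl succinate | COC(=O)CCC(=O)OC | starting material
4 | (E)-4-[3-bromo-5-methoxy-4-(methoxymethoxy)phenyl]-3-(methoxycarbonyl)but-3-enoic acid | COC(=O)/C(=C/c1cc(OC)c(OCOC)c(Br)c1)CC(=O)O | intermediate
5 | (3R)-4-[3-bromo-5-methoxy-4-(methoxymethoxy)phenyl]-3-(methoxycarbonyl)butanoic acid | OC(=O)C[C@@H](Cc1cc(OC)c(OCOC)c(Br)c1)C(=O)OC | intermediate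
6 | (3R)-3-[3-bromo-5-methoxy-4-(methoxymethoxy)benzyl]-4-hydroxybutanoic acid | OC(=O)C[C@@H](Cc1cc(OC)c(OCOC)c(Br)c1)CO | intermediate
7 | (4R)-4-[3-bromo-5-methoxy-4-(methoxymethoxy)benzyl]dihydrofuran-2(3H)-one | O=C1C[C@@H](Cc2cc(OC)c(OCOC)c(Br)c2)CO1 | intermediate
8 | 5-iodovanillin | COc1cc(C=O)cc(I)c1O | starting material
9 | 3-iodo-5-methoxy-4-(methoxymethoxy)benzaldehyde | COCOc1c(I)cc(C=O)cc1OC | intermediate
10 | [3-iodo-5-methoxy-4-(methoxymethoxy)phenyl]methanol | COCOc1c(I)cc(CO)cc1OC | intermediate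
11 | 5-(bromomethyl)-1-iodo-3-methoxy-2-(methoxymethoxy)benzene | COCOc1c(I)cc(CBr)cc1OC | intermediate
12 | lithium enolate of 7 | [Li+].[O-]C1=C[C@@H](Cc2cc(OC)c(OCOC)c(Br)c2)CO1 | intermediate
13 | (3R,4R)-4-[3-bromo-5-methoxy-4-(methoxymethoxy)benzyl]-3-[3-iodo-5-methoxy-4-(methoxymethoxy)benzyl]dihydrofuran-2(3H)-one | O=C1OC[C@H](Cc2cc(OC)c(OCOC)c(Br)c2)[C@H]1Cc1cc(OC)c(OCOC)c(I)c1 | intermediate
14 | (2R,3R)-2-[3-bromo-5-methoxy-4-(methoxymethoxy)benzyl]-3-[3-iodo-5-methoxy-4-(methoxymethoxy)benzyl]butane-1,4-diol | OC[C@H](Cc1cc(OC)c(OCOC)c(I)c1)[C@H](CO)Cc1cc(OC)c(OCOC)c(Br)c1 | intermediate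
15 | (2R,3R)-2-(3-bromo-4-hydroxy-5-methoxybenzyl)-3-(4-hydroxy-3-iodo-5-methoxybenzyl)butane-1,4-diol | OC[C@H](Cc1cc(OC)c(O)c(I)c1)[C@H](CO)Cc1cc(OC)c(O)c(Br)c1 | intermediate
16 | C2 p-quinone methide of 15 (exocyclic alkene geometry undefined) | OC[C@H](Cc1cc(OC)c(O)c(I)c1)[C@H](CO)C=C1C=C(OC)C(=O)C(Br)=C1 | intermediate
17 | (2S,3R,4R)-2-(3-bromo-4-hydroxy-5-methoxyphenyl)-3-(hydroxymethyl)-4-(4-hydroxy-3-iodo-5-methoxybenzyl)tetrahydrofuran | COc1cc(cc(Br)c1O)[C@H]1OC[C@H](Cc2cc(OC)c(O)c(I)c2)[C@@H]1CO | intermediate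
18 | C6 p-quinone methide of 17 (exocyclic alkene geometry undefined) | COc1cc(cc(Br)c1O)[C@H]1OC[C@H](C=C2C=C(OC)C(=O)C(I)=C2)[C@@H]1CO | intermediate
19 | 5-bromo-5'-iodopinoresinol, (1R,2S,5R,6S) | COc1cc(cc(Br)c1O)[C@H]1OC[C@H]2[C@@H]1CO[C@@H]2c1cc(OC)c(O)c(I)c1 | intermediate
20 | vanillin | COc1cc(C=O)ccc1O | starting material
21 | 3-methoxy-4-(triisopropylsilyloxy)benzaldehyde | COc1cc(C=O)ccc1O[Si](C(C)C)(C(C)C)C(C)C | intermediate
22 | [4-(2,2-dibromovinyl)-2-methoxyphenoxy]triisopropylsilane | COc1cc(C=C(Br)Br)ccc1O[Si](C(C)C)(C(C)C)C(C)C | intermediate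
23 | lithium [3-methoxy-4-(triisopropylsilyloxy)phenyl]acetylide | [Li]C#Cc1ccc(O[Si](C(C)C)(C(C)C)C(C)C)c(OC)c1 | intermediate
24 | 3-[3-methoxy-4-(triisopropylsilyloxy)phenyl]prop-2-yn-1-ol | OCC#Cc1ccc(O[Si](C(C)C)(C(C)C)C(C)C)c(OC)c1 | intermediate
25 | benzofuran from the heteroannulation (ring-B phenol and 3'-CH2OH free) | COc1cc(cc(Br)c1O)[C@H]1OC[C@H]2[C@@H]1CO[C@@H]2c1cc(OC)c2oc(-c3ccc(O[Si](C(C)C)(C(C)C)C(C)C)c(OC)c3)c(CO)c2c1 | intermediate
26 | tris-TIPS benzofuran | COc1cc(cc(Br)c1O[Si](C(C)C)(C(C)C)C(C)C)[C@H]1OC[C@H]2[C@@H]1CO[C@@H]2c1cc(OC)c2oc(-c3ccc(O[Si](C(C)C)(C(C)C)C(C)C)c(OC)c3)c(CO[Si](C(C)C)(C(C)C)C(C)C)c2c1 | intermediate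
27 | tris-TIPS (2'S,3'S)-cis-dihydrobenzofuran aryl bromide | COc1cc(cc(Br)c1O[Si](C(C)C)(C(C)C)C(C)C)[C@H]1OC[C@H]2[C@@H]1CO[C@@H]2c1cc(OC)c2c(c1)[C@@H](CO[Si](C(C)C)(C(C)C)C(C)C)[C@@H](c1ccc(O[Si](C(C)C)(C(C)C)C(C)C)c(OC)c1)O2 | intermediate
28 | acetovanillone | CC(=O)c1ccc(O)c(OC)c1 | starting material
29 | 1-[3-methoxy-4-(triisopropylsilyloxy)phenyl]ethanone | CC(=O)c1ccc(O[Si](C(C)C)(C(C)C)C(C)C)c(OC)c1 | intermediate
30 | triisopropyl{2-methoxy-4-[1-(trimethylsilyloxy)vinyl]phenoxy}silane | C=C(O[Si](C)(C)C)c1ccc(O[Si](C(C)C)(C(C)C)C(C)C)c(OC)c1 | intermediate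
31 | 3-hydroxy-1-[3-methoxy-4-(triisopropylsilyloxy)phenyl]propan-1-one | OCCC(=O)c1ccc(O[Si](C(C)C)(C(C)C)C(C)C)c(OC)c1 | intermediate
32 | 3-(tert-butyldimethylsilyloxy)-1-[3-methoxy-4-(triisopropylsilyloxy)phenyl]propan-1-one | CC(C)(C)[Si](C)(C)OCCC(=O)c1ccc(O[Si](C(C)C)(C(C)C)C(C)C)c(OC)c1 | intermediate
33 | (Z)-trimethylsilyl enol ether of 32 | C[Si](C)(C)O/C(=C\CO[Si](C)(C)C(C)(C)C)c1ccc(O[Si](C(C)C)(C(C)C)C(C)C)c(OC)c1 | intermediate
34 | rac-2-bromo-3-(tert-butyldimethylsilyloxy)-1-[3-methoxy-4-(triisopropylsilyloxy)phenyl]propan-1-one | CC(C)(C)[Si](C)(C)OCC(Br)C(=O)c1ccc(O[Si](C(C)C)(C(C)C)C(C)C)c(OC)c1 | intermediate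
35 | ring-B aryllithium from 27 | COc1cc(cc([Li])c1O[Si](C(C)C)(C(C)C)C(C)C)[C@H]1OC[C@H]2[C@@H]1CO[C@@H]2c1cc(OC)c2c(c1)[C@@H](CO[Si](C(C)C)(C(C)C)C(C)C)[C@@H](c1ccc(O[Si](C(C)C)(C(C)C)C(C)C)c(OC)c1)O2 | intermediate
36 | ring-B arylzinc iodide | COc1cc(cc([Zn]I)c1O[Si](C(C)C)(C(C)C)C(C)C)[C@H]1OC[C@H]2[C@@H]1CO[C@@H]2c1cc(OC)c2c(c1)[C@@H](CO[Si](C(C)C)(C(C)C)C(C)C)[C@@H](c1ccc(O[Si](C(C)C)(C(C)C)C(C)C)c(OC)c1)O2 | intermediate
37 | pentasilylated target (four TIPS, one TBS), arm centre S | COc1cc(C(=O)[C@H](CO[Si](C)(C)C(C)(C)C)c2cc([C@H]3OC[C@H]4[C@@H]3CO[C@@H]4c3cc(OC)c4c(c3)[C@@H](CO[Si](C(C)C)(C(C)C)C(C)C)[C@@H](c3ccc(O[Si](C(C)C)(C(C)C)C(C)C)c(OC)c3)O4)cc(OC)c2O[Si](C(C)C)(C(C)C)C(C)C)ccc1O[Si](C(C)C)(C(C)C)C(C)C | intermediate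
38 | CNP0174045.1 | COc1cc(C(=O)[C@H](CO)c2cc([C@H]3OC[C@H]4[C@@H]3CO[C@@H]4c3cc(OC)c4c(c3)[C@@H](CO)[C@@H](c3ccc(O)c(OC)c3)O4)cc(OC)c2O)ccc1O | target

**Totals and risks**

Total step count: 25. Longest linear sequence: 13 (steps 1–4, 8–11, 15–17, 24, 25).

**1. Step 17.**
- What may go wrong:
  - the catalyst may not turn over on a tetrasubstituted, doubly aryl-conjugated double bond flanked by a bulky silyloxymethyl group;
  - it may discriminate the two faces poorly;
  - it may cause reductive loss of bromine from ring B.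
- Fallback (known chemistry; sets out from 19 and 21, comes back at 27): the two centres of ring C are made by an enantioselective intramolecular carbene C–H insertion, the established route to cis-2-aryl-2,3-dihydrobenzofuran-3-carboxylates, instead of by reduction.
- Methyl bromoacetate and zinc dust in THF give the Reformatsky reagent (2-methoxy-2-oxoethyl)zinc bromide F1. It is coupled at the aryl iodide of 19 under Pd(PPh3)4, the excess reagent first metalating both phenols, to give the methyl arylacetate F2.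
- With iodine replaced by an alkyl group the ring-B bromophenol is clearly the more acidic phenol. One equivalent each of DBU and TIPSCl should therefore give the ring-B mono-TIPS ether F3.
- NaBH4 reduction of 21 gives 3-methoxy-4-(triisopropylsilyloxy)benzyl alcohol F4. Mitsunobu etherification (PPh3, DIAD, THF) joins it to the remaining ring-A phenol and gives the benzyl aryl ether F5.
- Diazo transfer (4-acetamidobenzenesulfonyl azide, DBU, MeCN) gives the aryldiazoacetate F6.
- The dirhodium tetracarboxylate Rh2(R-PTTL)4 (or its antipode) in toluene at −60 °C inserts the carbene into the benzylic ether C–H bond. This should give the cis (2'S,3'R) methyl ester F7, which has the same spatial arrangement as 27; the descriptor changes only through CIP ranking.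
- i-Bu2AlH at −78 °C reduces the ester without epimerisation to the primary alcohol F8, and TIPSOTf/2,6-lutidine gives 27.

**2. Step 11.**
- What may go wrong:
  - further hydride abstraction from the new benzylic ether positions C2 and C6, which stay para to free phenols;
  - carbon instead of oxygen attack on a quinone methide;
  - reopening of the ethers with loss of the exo,exo configuration.
- Fallback (sets out from 15, comes back at 19): the oxidation is separated from quinone methide release.
- TBSCl/imidazole/DMF gives the tetrakis-TBS ether F9.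
- Wohl–Ziegler bromination (NBS, 2 equiv, AIBN, PhCF3, 80 °C) gives the bis(benzylic bromide) F10 as an epimer mixture whose new centres are lost again.
- Bu4NF in THF at −20 °C unmasks the phenoxides. These expel bromide by 1,6-elimination to the same quinone methides 16 and 18 in an oxidant-free, acid-free medium, and the liberated primary alkoxides close both rings to 19.

**3. Step 24.**
- What may go wrong:
  - oxygen-to-carbon silyl migration in the aryllithium before zinc arrives;
  - slow transmetalation and reductive elimination next to the ortho silyloxy group;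
  - β-elimination of silyloxide from the nickel-bound enolate;
  - enolisation of the product.
- Fallback (sets out from 27 and 29, comes back at 38): the ring B–Cα bond is made first without a stereocentre.
- Palladium-catalysed ketone α-arylation (Pd2(dba)3, XPhos, K3PO4, toluene, 80 °C) gives the deoxybenzoin F11.
- TMSOTf/Et3N gives the (Z)-trimethylsilyl enol ether F12.
- Catalytic asymmetric hydroxymethylation with aqueous formaldehyde (Sc(OTf)3, chiral 2,2'-bipyridine diol ligand, DME, −20 °C) sets the arm centre and gives the (S)-α-hydroxymethyl ketone F13.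
- F13 is desilylated under the conditions of step 25 to 38.

**Further compounds**

F1 | step 17 | (2-methoxy-2-oxoethyl)zinc bromide | COC(=O)C[Zn]Br
F2 | step 17 | methyl arylacetate (iodine of 19 replaced by CH2CO2Me) | COc1cc(cc(Br)c1O)[C@H]1OC[C@H]2[C@@H]1CO[C@@H]2c1cc(OC)c(O)c(CC(=O)OC)c1
F3 | step 17 | ring-B mono-TIPS ether of F2 | COc1cc(cc(Br)c1O[Si](C(C)C)(C(C)C)C(C)C)[C@H]1OC[C@H]2[C@@H]1CO[C@@H]2c1cc(OC)c(O)c(CC(=O)OC)c1
F4 | step 17 | 3-methoxy-4-(triisopropylsilyloxy)benzyl alcohol | COc1cc(CO)ccc1O[Si](C(C)C)(C(C)C)C(C)C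
F5 | step 17 | ring-A benzyl aryl ether | COc1cc(cc(Br)c1O[Si](C(C)C)(C(C)C)C(C)C)[C@H]1OC[C@H]2[C@@H]1CO[C@@H]2c1cc(OC)c(OCc2ccc(O[Si](C(C)C)(C(C)C)C(C)C)c(OC)c2)c(CC(=O)OC)c1
F6 | step 17 | aryldiazoacetate | COc1cc(cc(Br)c1O[Si](C(C)C)(C(C)C)C(C)C)[C@H]1OC[C@H]2[C@@H]1CO[C@@H]2c1cc(OC)c(OCc2ccc(O[Si](C(C)C)(C(C)C)C(C)C)c(OC)c2)c(C(=[N+]=[N-])C(=O)OC)c1
F7 | step 17 | cis (2'S,3'R) methyl 2',3'-dihydrobenzofuran-3'-carboxylate | COc1cc(cc(Br)c1O[Si](C(C)C)(C(C)C)C(C)C)[C@H]1OC[C@H]2[C@@H]1CO[C@@H]2c1cc(OC)c2c(c1)[C@@H](C(=O)OC)[C@@H](c1ccc(O[Si](C(C)C)(C(C)C)C(C)C)c(OC)c1)O2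
F8 | step 17 | cis (2'S,3'S) 3'-hydroxymethyl dihydrobenzofuran | COc1cc(cc(Br)c1O[Si](C(C)C)(C(C)C)C(C)C)[C@H]1OC[C@H]2[C@@H]1CO[C@@H]2c1cc(OC)c2c(c1)[C@@H](CO)[C@@H](c1ccc(O[Si](C(C)C)(C(C)C)C(C)C)c(OC)c1)O2
F9 | step 11 | tetrakis-TBS ether of 15 | CC(C)(C)[Si](C)(C)OC[C@H](Cc1cc(OC)c(O[Si](C)(C)C(C)(C)C)c(I)c1)[C@H](CO[Si](C)(C)C(C)(C)C)Cc1cc(OC)c(O[Si](C)(C)C(C)(C)C)c(Br)c1
F10 | step 11 | bis(benzylic bromide) of F9 (benzylic centres undefined) | CC(C)(C)[Si](C)(C)OC[C@H](C(Br)c1cc(OC)c(O[Si](C)(C)C(C)(C)C)c(I)c1)[C@H](CO[Si](C)(C)C(C)(C)C)C(Br)c1cc(OC)c(O[Si](C)(C)C(C)(C)C)c(Br)c1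
F11 | step 24 | deoxybenzoin (ring B–CH2–CO–ring E), four TIPS | COc1cc(C(=O)Cc2cc([C@H]3OC[C@H]4[C@@H]3CO[C@@H]4c3cc(OC)c4c(c3)[C@@H](CO[Si](C(C)C)(C(C)C)C(C)C)[C@@H](c3ccc(O[Si](C(C)C)(C(C)C)C(C)C)c(OC)c3)O4)cc(OC)c2O[Si](C(C)C)(C(C)C)C(C)C)ccc1O[Si](C(C)C)(C(C)C)C(C)C
F12 | step 24 | (Z)-trimethylsilyl enol ether of F11 | COc1cc(/C(O[Si](C)(C)C)=C/c2cc([C@H]3OC[C@H]4[C@@H]3CO[C@@H]4c3cc(OC)c4c(c3)[C@@H](CO[Si](C(C)C)(C(C)C)C(C)C)[C@@H](c3ccc(O[Si](C(C)C)(C(C)C)C(C)C)c(OC)c3)O4)cc(OC)c2O[Si](C(C)C)(C(C)C)C(C)C)ccc1O[Si](C(C)C)(C(C)C)C(C)C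
F13 | step 24 | (S)-α-hydroxymethyl ketone, four TIPS | COc1cc(C(=O)[C@H](CO)c2cc([C@H]3OC[C@H]4[C@@H]3CO[C@@H]4c3cc(OC)c4c(c3)[C@@H](CO[Si](C(C)C)(C(C)C)C(C)C)[C@@H](c3ccc(O[Si](C(C)C)(C(C)C)C(C)C)c(OC)c3)O4)cc(OC)c2O[Si](C(C)C)(C(C)C)C(C)C)ccc1O[Si](C(C)C)(C(C)C)C(C)C
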